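The data were generated by integration for an exercise.

If starting material turned straight into product, the dusk run would read 71.8% product at 2.50 min, but it reads 15.6%. On the list of suspects, starting material and reagent bind reversibly to intermediate, which gives product and by-product; starting material and product form idle adduct; and the protic impurity quenches starting material. I have to compare four flasks at 6.0 min.

the same everywhere: starting material 0.13 M

|  | reagent | protic impurity | temperature | remark | time |
|---|---|---|---|---|---|
| dusk | 5 equiv | 0.091 M | 32 °C | run made earlier |  |
| summer | 5 equiv | 0.14 M | 60 °C | run made earlier |  |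
| dawn | 10 equiv | 0.065 M | 32 °C | run made earlier |  |
| Wednesday's | 5.00 equiv | 0.0650 M | 70 °C |  | 6.0 min |
| Sunday's | 5.00 equiv | 0.0650 M | 45 °C |  | 6.0 min |
| Monday's | 5.00 equiv | 0.0650 M |  | at 70 °C until 4.0 min, from then on at 20 °C | 6.0 min |
| Tuesday's | 5.00 equiv | 0.0650 M | 20 °C |  | 6.0 min |

- dusk (time / min: product / %, starting material / %): 2.50: 15.6, 28.2; 4.00: 21.7, 21.2; 8.00: 29.4, 11.4; 15.0: 32.0, 6.6; 30.0: 29.7, 4.2
- summer (time / min: product / %, starting material / %): 0.667: 23.9, 13.9; 2.00: 22.5, 4.8; 3.00: 19.2, 3.2; 5.00: 14.9, 2.2; 8.00: 12.0, 1.7
- dawn (time / min: product / %, starting material / %): 2.50: 24.7, 22.3; 8.00: 44.0, 9.4; 12.0: 47.2, 6.9; 20.0: 46.7, 6.0; 30.0: 44.0, 5.2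

(each reading ± 0.3 percentage points)

- percent here means starting material units held: one idle adduct counts as two
- what is said of product includes idle adduct
- on the list of suspects stand: starting material + reagent <-> intermediate; intermediate <-> product + by-product; starting material + product <-> idle adduct; starting material + protic impurity -> quenched substrate
- in an amount of product, one idle adduct counts as one product

* the flask with the highest amount of product, in percent of the starting material charged ("all alike" if they lie within 1.5 percentage points) (Wednesday's / Sunday's / Monday's / Tuesday's / all alike)
* final product, as a percentage of the starting material charged, in Wednesday's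
* final product, as a percentage of the starting material charged, in Sunday's
* final product, as a percentage of the starting material charged, in Monday's
* final product, as a percentage of the starting material charged, in Tuesday's

The puzzle lies in the gap, the percent found in neither column at 2.50 min. From the dusk run to the dawn run, reagent goes from 5 equiv to 10 equiv and protic impurity falls from 0.091 M to 0.065 M. Product rises by a factor of 1.58, yet the gap stands at 53.0% against 56.2%.

I treat the binding as a fast pre-equilibrium, so c(intermediate) follows c(starting material) times c(reagent). The starting material readings and the reagent charges then give a factor of 1.58, matching the product factor from a different column. Each gap holds intermediate, quenched substrate and the second unit of any idle adduct, which I leave aside in this estimate. Quenching goes with c(protic impurity) times c(starting material), and if I let the protic impurity charges and the starting material readings at 2.50 min stand for the averages, I estimate that the dusk run has quenched 1.77 times as much as the dawn run. The two gaps then solve to 0.741. This is the hold ratio, c(intermediate)/c(starting material) at 5 equiv and 32 °C, and at a fixed temperature it scales with c(reagent).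

By this estimate the dusk gap splits into 20.9% intermediate and 35.3% quenched substrate, while the dawn gap holds 33.1% intermediate, more than the dusk run, and 19.9% quenched substrate. The free share, 1/(1 + hold ratio), is the part of starting material plus intermediate that stands as starting material: 57.4% in the dusk run and 40.3% in the dawn run. At 2.50 min this estimate puts more of the dusk run in intermediate than in product, and I expect a low product figure in Tuesday's, at 20 °C, to sit beside such a store of intermediate too.

The forecast gives 30% for Wednesday's, 38% for Sunday's, 32% for Monday's and 9% for Tuesday's, so Sunday's leads; of Tuesday's it says “this is still lagging”.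

The flasks give 28.2% for Wednesday's, 37.0% for Sunday's, 29.2% for Monday's and 13.1% for Tuesday's, so Sunday's leads, as forecast.

    starting material + reagent ⇌ intermediate (K = 1.50 M⁻¹, k = 1.20 M⁻¹ min⁻¹, Ea = 51.0 kJ mol⁻¹, ΔH = −17.0 kJ mol⁻¹)
    intermediate ⇌ product + by-product (K = 0.370 M, k = 0.0700 min⁻¹, Ea = 81.0 kJ mol⁻¹, ΔH = −11.0 kJ mol⁻¹)
    starting material + product ⇌ idle adduct, settled at all times (K = 4.00 M⁻¹, ΔH = −57.0 kJ mol⁻¹)
    starting material + protic impurity → quenched substrate (k = 2.20 M⁻¹ min⁻¹, Ea = 50.0 kJ mol⁻¹)
    (constants at 20 °C)

Tuesday's 13.1% product stands beside 27.7% intermediate and 30.8% starting material at 6.00 min, which the product figure doesn't show. Its hold ratio is 0.900, above the 0.741 I read from the runs at 32 °C, and Tuesday's, left ten times as long, reaches 39.7% product at 60.0 min. The neighbouring flask is Tuesday's with 12.0 equiv of reagent. Scaling Tuesday's ratio by the charges predicts 2.16 for it, and the neighbour stands at 2.25, with 40.9% intermediate against 18.2% starting material. Its product at 6.00 min is 20.3%.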